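**Retrosynthetic overview**
- The target is (2S)-5,7,4'-trihydroxy-3'-methoxy-6-prenylflavanone. Rings A and B are bought as benzene rings. Ring C (O1, C2, C3, C4, C4a, C8a) is the only ring built, and it is closed last.
- Enabling feature: O1–C8a=C4a–C4=O is a vinylogous ester shared by rings A and C. It is the retron of a formal [4+2] between an aldehyde C=O and a C3=C4–C4a=C8a unit. C8a lies ortho to C4 and meta to the oxygens on C5 and C7, so a fluorine on C8a behaves as a vinylogous acyl fluoride.
- Key disconnection, both bonds in one flask: C2–C3 (C3 carbanion onto the aldehyde carbon of O-protected vanillin) and O1–C8a (the former aldehyde oxygen displaces fluoride). C4 is carried as its (R)-tert-butanesulfinyl imine, which acidifies C3–H, controls C2 and activates C8a, and is hydrolysed afterwards.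
- The fluoro ketone comes from 5-fluororesorcinol by two directed metalations: prenyl between the two protected oxygens, acetyl between fluorine and oxygen. This fixes the 6-prenyl pattern before ring C exists, and acid removes the MOM groups at the end.

Key step: step 6

Assumption: the (R)-configured sulfinyl group is taken to direct the aldehyde addition to the (S)-carbinol centre, as inferred from the known aldol-type additions of such metalloenamines to aryl aldehydes; should the opposite sense be found, the equally available (S)-sulfinamide is used and nothing else changes.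

Step 1
Reactants: 1 5-fluorobenzene-1,3-diol
Product: 2 1-fluoro-3,5-bis(methoxymethoxy)benzene
Conditions: NaH, MOMCl, DMF, 0 → 23 °C
Reagents that add atoms: chloromethyl methyl ether (MOMCl), COCCl
Why: NaH deprotonates both phenols and MOMCl alkylates them on oxygen (Williamson-type ether synthesis), giving acetals that are stable to organolithiums, direct both later metalations and fall off in mild acid.

Step 2
Reactants: 2 1-fluoro-3,5-bis(methoxymethoxy)benzene; 3 1-bromo-3-methylbut-2-ene (prenyl bromide)
Product: 5 5-fluoro-1,3-bis(methoxymethoxy)-2-(3-methylbut-2-en-1-yl)benzene, via aryllithium 4 (not isolated)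
Conditions: n-BuLi, Et2O, −20 °C; CuBr·SMe2 (10 mol %), 3, −78 → 23 °C
Reagents that add atoms: none
Why: Directed ortho-metalation, in which n-BuLi in a weakly coordinating solvent is held by both acetal groups and should remove the proton between them rather than one next to fluorine, followed by copper-assisted SN2 alkylation at the unsubstituted terminus of the allylic bromide.

Step 3
Reactants: 5 5-fluoro-1,3-bis(methoxymethoxy)-2-(3-methylbut-2-en-1-yl)benzene; 6 N-methoxy-N-methylacetamide
Product: 9 1-[6-fluoro-2,4-bis(methoxymethoxy)-3-(3-methylbut-2-en-1-yl)phenyl]ethan-1-one, via aryllithium 7 (not isolated), via lithium hemiaminal adduct 8 (not isolated)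
Conditions: s-BuLi, THF, −78 °C; 6, −78 → −20 °C; H2O
Reagents that add atoms: none
Why: The two remaining ring protons of 5 are equivalent and each is flanked by fluorine and an OMOM group, so directed ortho-metalation at −78 °C (below the aryne threshold) is unambiguous, and the Weinreb ketone synthesis stops at adduct 8 until the aqueous quench.

Step 4
Reactants: 9 1-[6-fluoro-2,4-bis(methoxymethoxy)-3-(3-methylbut-2-en-1-yl)phenyl]ethan-1-one; 10 (R)-2-methylpropane-2-sulfinamide
Product: 11 (R,E)-N-{1-[6-fluoro-2,4-bis(methoxymethoxy)-3-(3-methylbut-2-en-1-yl)phenyl]ethylidene}-2-methylpropane-2-sulfinamide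
Conditions: Ti(OEt)4 (3 equiv), THF, 75 °C (sealed vessel)
Reagents that add atoms: none
Why: Ti(OEt)4 serves as Lewis acid and water scavenger in the condensation to the N-sulfinyl ketimine, a reaction with close precedent on ortho-fluoroacetophenones, and the sulfur stereocentre is not touched.

Step 5
Reactants: 12 4-hydroxy-3-methoxybenzaldehyde (vanillin)
Product: 13 3-methoxy-4-(methoxymethoxy)benzaldehyde
Conditions: NaH, MOMCl, DMF, 0 → 23 °C
Reagents that add atoms: chloromethyl methyl ether (MOMCl), COCCl
Why: Williamson-type O-alkylation masks the acidic phenol, which would otherwise quench the carbanion of step 6, with the same acid-labile group used on ring A.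

Step 6
Reactants: 11 (R,E)-N-{1-[6-fluoro-2,4-bis(methoxymethoxy)-3-(3-methylbut-2-en-1-yl)phenyl]ethylidene}-2-methylpropane-2-sulfinamide; 13 3-methoxy-4-(methoxymethoxy)benzaldehyde
Product: 17 (R)-N-{(2S,4E)-2-[3-methoxy-4-(methoxymethoxy)phenyl]-5,7-bis(methoxymethoxy)-6-(3-methylbut-2-en-1-yl)-2,3-dihydro-4H-chromen-4-ylidene}-2-methylpropane-2-sulfinamide, via lithium azaenolate 14 (not isolated), via bromomagnesium azaenolate 15 (not isolated), via bromomagnesium alkoxide 16 (not isolated)
Conditions: LiN(i-Pr)2 (LDA, 1.05 equiv), THF, −78 °C; MgBr2·OEt2 (2 equiv), −78 °C; 13 (limiting component), −78 °C; then DMPU, −78 → 23 °C; pH 7 buffer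
Reagents that add atoms: none
Why: Proposed new method: LDA removes a methyl proton of 11, MgBr2 converts lithium azaenolate 14 into metalloenamine 15, and 15 adds to aldehyde 13 to form C2–C3 (the known aldol-type addition of N-tert-butanesulfinyl metalloenamines), after which warming lets the alkoxide oxygen of 16 attack the fluorine-bearing C8a and expel fluoride by addition–elimination (SNAr) to form O1–C8a. The closest known reaction types are the domino imine-addition–SNAr and aldol–SNAr annulations of 2-fluoroaryl carbonyl compounds and, in its bond set, the stepwise aldol–cyclisation pathway of the hetero-Diels–Alder reaction of 1-alkoxy-3-silyloxydienes with aldehydes; what is new is the union of an auxiliary-controlled addition with an oxygen SNAr on an oxygenated ring. Ring C closes in a 6-endo-trig mode with respect to the C4a=C8a bond, helped by magnesium or lithium bound to the departing fluorine and by the second equivalent of MgBr2 on the C=N–S=O unit. The C2 stereocentre is set by the sulfur stereocentre in a closed six-membered magnesium-bridged chair (aryl group of 13 equatorial, tert-butyl group turned away from the incoming aldehyde) and is kept in the ring closure because the C2–O bond is never broken. The step needs the SNAr to outrun loss of stereochemical information and elimination: reversal of the addition only returns 15 and 13, which recombine under the same auxiliary, β-hydroxy imines dehydrate less readily than β-hydroxy ketones, keeping 13 limiting suppresses hydride transfer from the alkoxide to free aldehyde, the base is used up as fluoride salt so that 17 is not left in base, and any C2 epimer of 17 is a diastereomer that chromatography removes. Site selectivity is built into 11, since C8a is the only ring carbon with a leaving group (which fixes the 6-prenyl pattern) and the oxygens on C5 and C7 stand meta to it, so the negative charge that the attack places on C4a, C6 and C8 is not opposed by them.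

Step 7
Reactants: 17 (R)-N-{(2S,4E)-2-[3-methoxy-4-(methoxymethoxy)phenyl]-5,7-bis(methoxymethoxy)-6-(3-methylbut-2-en-1-yl)-2,3-dihydro-4H-chromen-4-ylidene}-2-methylpropane-2-sulfinamide
Product: 18 (2S)-2-[3-methoxy-4-(methoxymethoxy)phenyl]-5,7-bis(methoxymethoxy)-6-(3-methylbut-2-en-1-yl)-2,3-dihydro-4H-chromen-4-one
Conditions: p-TsOH·H2O (cat.), THF–H2O, 23 °C
Reagents that add atoms: water, O
Why: Acid-catalysed imine hydrolysis with a non-nucleophilic acid adds water to the protonated C=N while the sulfinyl group still activates it, under conditions too mild for aryl MOM ethers, the prenyl alkene or the C2–O1 bond, so C2 stays (S).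

Step 8
Reactants: 18 (2S)-2-[3-methoxy-4-(methoxymethoxy)phenyl]-5,7-bis(methoxymethoxy)-6-(3-methylbut-2-en-1-yl)-2,3-dihydro-4H-chromen-4-one
Product: 19 (2S)-5,7-dihydroxy-2-(4-hydroxy-3-methoxyphenyl)-6-(3-methylbut-2-en-1-yl)-2,3-dihydro-4H-chromen-4-one
Conditions: HCl in MeOH (1.25 M), 35 °C, stopped at full conversion
Reagents that add atoms: none
Why: Acid-catalysed acetal exchange with methanol removes the three MOM groups, a deprotection with close precedent on prenylated flavanones, and the low temperature and short contact should keep the prenyl chain open and ring C closed so that C2 is not scrambled.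

**Compound list**
1 | 5-fluorobenzene-1,3-diol | Oc1cc(O)cc(F)c1 | starting material
2 | 1-fluoro-3,5-bis(methoxymethoxy)benzene | COCOc1cc(F)cc(OCOC)c1 | intermediate
3 | 1-bromo-3-methylbut-2-ene | CC(C)=CCBr | starting material
4 | [4-fluoro-2,6-bis(methoxymethoxy)phenyl]lithium | [Li]c1c(OCOC)cc(F)cc1OCOC | intermediate
5 | 5-fluoro-1,3-bis(methoxymethoxy)-2-(3-methylbut-2-en-1-yl)benzene | COCOc1cc(F)cc(OCOC)c1CC=C(C)C | intermediate
6 | N-methoxy-N-methylacetamide | CC(=O)N(C)OC | starting material
7 | [6-fluoro-2,4-bis(methoxymethoxy)-3-(3-methylbut-2-en-1-yl)phenyl]lithium | [Li]c1c(F)cc(OCOC)c(CC=C(C)C)c1OCOC | intermediate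
8 | lithium 1-[6-fluoro-2,4-bis(methoxymethoxy)-3-(3-methylbut-2-en-1-yl)phenyl]-1-[methoxy(methyl)amino]ethan-1-olate | CC(O[Li])(N(C)OC)c1c(F)cc(OCOC)c(CC=C(C)C)c1OCOC | intermediate
9 | 1-[6-fluoro-2,4-bis(methoxymethoxy)-3-(3-methylbut-2-en-1-yl)phenyl]ethan-1-one | CC(=O)c1c(F)cc(OCOC)c(CC=C(C)C)c1OCOC | intermediate
10 | (R)-2-methylpropane-2-sulfinamide | CC(C)(C)[S@@](=O)N | starting material
11 | (R,E)-N-{1-[6-fluoro-2,4-bis(methoxymethoxy)-3-(3-methylbut-2-en-1-yl)phenyl]ethylidene}-2-methylpropane-2-sulfinamide | C/C(=N\[S@](=O)C(C)(C)C)c1c(F)cc(OCOC)c(CC=C(C)C)c1OCOC | intermediate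
12 | 4-hydroxy-3-methoxybenzaldehyde | COc1cc(C=O)ccc1O | starting material
13 | 3-methoxy-4-(methoxymethoxy)benzaldehyde | COCOc1ccc(C=O)cc1OC | intermediate
14 | N-lithio (R)-N-(1-arylvinyl)-2-methylpropane-2-sulfinamide (lithium azaenolate of 11) | C=C(N([Li])[S@](=O)C(C)(C)C)c1c(F)cc(OCOC)c(CC=C(C)C)c1OCOC | intermediate
15 | N-bromomagnesio (R)-N-(1-arylvinyl)-2-methylpropane-2-sulfinamide (magnesium azaenolate of 11) | C=C(N([Mg]Br)[S@](=O)C(C)(C)C)c1c(F)cc(OCOC)c(CC=C(C)C)c1OCOC | intermediate
16 | bromomagnesium (1S)-alkoxide of the β-hydroxy N-sulfinyl ketimine from 15 and 13 | Br[Mg]O[C@@H](C/C(=N\[S@](=O)C(C)(C)C)c1c(F)cc(OCOC)c(CC=C(C)C)c1OCOC)c1ccc(OCOC)c(OC)c1 | intermediate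
17 | (R)-N-{(2S,4E)-2-[3-methoxy-4-(methoxymethoxy)phenyl]-5,7-bis(methoxymethoxy)-6-(3-methylbut-2-en-1-yl)-2,3-dihydro-4H-chromen-4-ylidene}-2-methylpropane-2-sulfinamide | COCOc1ccc([C@@H]2C/C(=N\[S@](=O)C(C)(C)C)c3c(OCOC)c(CC=C(C)C)c(OCOC)cc3O2)cc1OC | intermediate
18 | (2S)-2-[3-methoxy-4-(methoxymethoxy)phenyl]-5,7-bis(methoxymethoxy)-6-(3-methylbut-2-en-1-yl)-2,3-dihydro-4H-chromen-4-one | COCOc1ccc([C@@H]2CC(=O)c3c(OCOC)c(CC=C(C)C)c(OCOC)cc3O2)cc1OC | intermediate
19 | (2S)-5,7-dihydroxy-2-(4-hydroxy-3-methoxyphenyl)-6-(3-methylbut-2-en-1-yl)-2,3-dihydro-4H-chromen-4-one | COc1cc([C@@H]2CC(=O)c3c(cc(O)c(CC=C(C)C)c3O)O2)ccc1O | target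

Total step count: 8. Longest linear sequence: 7 steps (1, 2, 3, 4, 6, 7, 8, from 5-fluorobenzene-1,3-diol).

**Steps most likely to fail**

Step 6. On warming, the addition may reverse and diastereocontrol may erode. The adduct may also dehydrate, or fluoride displacement by the magnesium alkoxide may be too slow. The fallback uses known chemistry only, sets out from 9 and comes back at 18.
- The fluoride of 9 is displaced by hydroxide (KOH, DMSO–H2O, 80 °C) to give 1-[6-hydroxy-2,4-bis(methoxymethoxy)-3-(3-methylbut-2-en-1-yl)phenyl]ethan-1-one F1. Its only free phenol sits where O1 must be.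
- Claisen–Schmidt condensation of F1 and 13 (KOH, EtOH, 23 °C) gives the (E)-2'-hydroxychalcone F2.
- Oxa-Michael ring closure (NaOAc, EtOH, reflux) gives the racemic tri-MOM flavanone F3.
- Kinetic resolution follows by asymmetric transfer hydrogenation (RuCl(p-cymene)[(R,R)-TsDPEN], HCO2H–Et3N, EtOAc, 23 °C, stopped near half conversion). It should reduce the (R)-enantiomer to the cis-(2R,4R)-flavan-4-ol F4 and leave (S)-configured 18, which is separated by chromatography.

Step 2. Metalation may take place next to fluorine instead of between the two acetal groups, with aryne formation from that anion. The fallback avoids ring metalation altogether, sets out from 1 and comes back at 9, replacing steps 1 to 3.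
- Friedel–Crafts acylation of 1 (AcOH, BF3·OEt2, 90 °C) occurs para to one hydroxyl and ortho to the other and gives 1-(2-fluoro-4,6-dihydroxyphenyl)ethan-1-one F5.
- Nuclear C-prenylation with 3 (KOH, MeOH–H2O, 0 → 23 °C) at the carbon between the two phenol oxygens gives 1-[6-fluoro-2,4-dihydroxy-3-(3-methylbut-2-en-1-yl)phenyl]ethan-1-one F6.
- Double O-alkylation (NaH, MOMCl, DMF) gives 9.

Step 8. Brønsted acid may cyclise the prenyl chain onto a flanking phenol, add to the alkene, or slowly open ring C with loss of enantiopurity. The fallback replaces acid solvolysis by a buffered acetal-to-silyl-ether exchange, sets out from 18 and comes back at 19.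
- TMSOTf and 2,2'-bipyridyl (MeCN, 0 °C) convert the three aryl MOM ethers into the tris(trimethylsilyl) ether of the target F7.
- F7 is hydrolysed by water at neutral pH during work-up to give 19.

**Further compounds**
F1 | step 6 | 1-[6-hydroxy-2,4-bis(methoxymethoxy)-3-(3-methylbut-2-en-1-yl)phenyl]ethan-1-one | CC(=O)c1c(O)cc(OCOC)c(CC=C(C)C)c1OCOC
F2 | step 6 | (E)-1-[6-hydroxy-2,4-bis(methoxymethoxy)-3-(3-methylbut-2-en-1-yl)phenyl]-3-[3-methoxy-4-(methoxymethoxy)phenyl]prop-2-en-1-one | COCOc1ccc(/C=C/C(=O)c2c(O)cc(OCOC)c(CC=C(C)C)c2OCOC)cc1OC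
F3 | step 6 | racemic 2-[3-methoxy-4-(methoxymethoxy)phenyl]-5,7-bis(methoxymethoxy)-6-(3-methylbut-2-en-1-yl)-2,3-dihydro-4H-chromen-4-one | COCOc1ccc(C2CC(=O)c3c(OCOC)c(CC=C(C)C)c(OCOC)cc3O2)cc1OC
F4 | step 6 | (2R,4R)-2-[3-methoxy-4-(methoxymethoxy)phenyl]-5,7-bis(methoxymethoxy)-6-(3-methylbut-2-en-1-yl)-3,4-dihydro-2H-chromen-4-ol | COCOc1ccc([C@H]2C[C@@H](O)c3c(OCOC)c(CC=C(C)C)c(OCOC)cc3O2)cc1OC
F5 | step 2 | 1-(2-fluoro-4,6-dihydroxyphenyl)ethan-1-one | CC(=O)c1c(F)cc(O)cc1O
F6 | step 2 | 1-[6-fluoro-2,4-dihydroxy-3-(3-methylbut-2-en-1-yl)phenyl]ethan-1-one | CC(=O)c1c(F)cc(O)c(CC=C(C)C)c1O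
F7 | step 8 | (2S)-2-[3-methoxy-4-(trimethylsilyloxy)phenyl]-6-(3-methylbut-2-en-1-yl)-5,7-bis(trimethylsilyloxy)-2,3-dihydro-4H-chromen-4-one | COc1cc([C@@H]2CC(=O)c3c(cc(O[Si](C)(C)C)c(CC=C(C)C)c3O[Si](C)(C)C)O2)ccc1O[Si](C)(C)C
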